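The flavone is disconnected at the O1–C8a bond. Because O5 and O8 stand para on ring A and C8a is a C–H carbon, ring A can be carried as a 1,4-benzoquinone (carbonyls at C5 and C8, methoxy at C7) that bears the 1,3-diketone chain at C4a. In one operation the enol oxygen of that chain adds to C8a, which is beta to both the C5 and the C4 carbonyl, closing the pyranone ring, and tautomerisation delivers the 5,8-dihydroxy ring A. The precursor is 2-[3-(2,3-dimethoxyphenyl)-3-oxopropanoyl]-5-methoxy-1,4-benzoquinone, reached by mild oxidation of the corresponding hydroquinone; selective methylation of O8 finishes the synthesis.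

Key step: step 4

Remark on the chemistry: ring A is carried to the quinone as a free hydroquinone and not as methyl ethers, because a one-electron oxidative demethylation run with the enol already in place would be expected to close at the methoxy-bearing ortho carbon or to attack the enol. Flavone numbering (C4a, C5–C8, C8a) is used for ring A atoms in the open-chain compounds as well.

Step 1
Reactants: 1 methoxyhydroquinone (2-methoxybenzene-1,4-diol)
Product: 2 2',5'-dihydroxy-4'-methoxyacetophenone
Conditions: AcOH, BF3·OEt2, 90 °C; then H2O
Reagents that add atoms: acetic acid, CC(=O)O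
Why: Friedel–Crafts (Nencki-type) acylation of a polyoxygenated arene, which should go to C5 of 1, the only unhindered ring carbon that is both ortho to a hydroxyl and para to the methoxy group, and should stop after one acylation because the ortho-hydroxy ketone formed is deactivated.

Step 2
Reactants: 2 2',5'-dihydroxy-4'-methoxyacetophenone; 3 2,3-dimethoxybenzoyl chloride
Product: 4 1-(2,5-dihydroxy-4-methoxyphenyl)-3-(2,3-dimethoxyphenyl)propane-1,3-dione
Conditions: LiN(SiMe3)2 (4 equiv), THF, −78 °C to rt, Ar; then cold 1 M HCl
Reagents that add atoms: none
Why: Claisen-type C-acylation of a ketone enolate with an acid chloride, run on the unprotected phenol as its lithium polyanion, in which the aggregated phenoxides should stay unreactive, the enolate carbon should be acylated and the fourth equivalent of base takes up the acidic diketone proton, while the cold, mildly acidic work-up avoids cyclodehydration through the C2' hydroxyl.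

Step 3
Reactants: 4 1-(2,5-dihydroxy-4-methoxyphenyl)-3-(2,3-dimethoxyphenyl)propane-1,3-dione
Product: 5 2-[3-(2,3-dimethoxyphenyl)-3-oxopropanoyl]-5-methoxy-1,4-benzoquinone (kept in solution and used at once)
Conditions: Ag2O (2 equiv), Na2SO4, CH2Cl2, 0 °C, dark, 20 min; filtered through Celite
Reagents that add atoms: none
Why: Oxidation of a hydroquinone to the para-benzoquinone with Ag2O is the standard entry to 2-acyl-1,4-benzoquinones, and it should work here because the neutral, heterogeneous two-electron oxidant leaves the 1,3-diketone and the dimethoxyphenyl ring alone and is filtered off, so that no oxidant travels with 5 into the ring closure.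

Step 4
Reactants: 5 2-[3-(2,3-dimethoxyphenyl)-3-oxopropanoyl]-5-methoxy-1,4-benzoquinone
Product: 6 5,8-dihydroxy-7-methoxy-2-(2,3-dimethoxyphenyl)-4H-chromen-4-one
Conditions: filtrate of step 3 diluted with degassed CH2Cl2 (0.005 M), 2,6-lutidine (0.2 equiv), −20 °C to rt, Ar
Reagents that add atoms: none
Why: Proposed new method: the Z-enol (or enolate) oxygen on C2 of the diketone chain should add to C8a of the quinone, the ring C–H carbon that is beta to both the C5 quinone carbonyl and the side-chain C4 carbonyl, after which transfer of the C8a proton to O8 aromatises ring A to the 5,8-hydroquinone with no net change of oxidation level. The closest known reaction types are the conjugate addition of oxygen nucleophiles to C3 of 2-acyl-1,4-benzoquinones, the closure of 2-(2-hydroxybenzoyl)quinones to xanthones, and the oxa-Michael cyclisation of 1,3-diketone enols onto enones and ynones that gives 4-pyranones. The pyranone ring closes in the 6-endo-trig mode across the C4a=C8a bond. No stereocentre results, because the sp3 carbon that appears at C8a after the addition is lost again on enolisation. The step needs O- and not C-attack and 1,4- and not 1,2-addition: the central carbon C3 could reach a ring carbon only through a four-membered ring, and addition of the enol oxygen to the C5 carbonyl carbon, the only other site within six-membered reach, gives a hemiketal that can revert, whereas the C8a adduct aromatises irreversibly. High dilution and a weak, hindered base should keep intermolecular C-arylation of the diketone and quinone–hydroquinone electron transfer slower than the intramolecular closure.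

Step 5
Reactants: 6 5,8-dihydroxy-7-methoxy-2-(2,3-dimethoxyphenyl)-4H-chromen-4-one
Product: 7 5-hydroxy-2',3',7,8-tetramethoxyflavone (5-hydroxy-7,8-dimethoxy-2-(2,3-dimethoxyphenyl)-4H-chromen-4-one)
Conditions: MeI (1.1 equiv), K2CO3 (1.5 equiv), degassed acetone, 40 °C, Ar
Reagents that add atoms: iodomethane, CI
Why: Williamson ether synthesis that should be selective for O8, because the C5 hydroxyl is held in a hydrogen bond to the C4 carbonyl and is neither deprotonated nor alkylated readily under these mild conditions with a limited amount of MeI, while exclusion of air protects the hydroquinone from oxidation.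

Compound list
1 | methoxyhydroquinone (2-methoxybenzene-1,4-diol) | COc1cc(O)ccc1O | starting material
2 | 2',5'-dihydroxy-4'-methoxyacetophenone | CC(=O)c1cc(O)c(OC)cc1O | intermediate
3 | 2,3-dimethoxybenzoyl chloride | COc1cccc(C(=O)Cl)c1OC | starting material
4 | 1-(2,5-dihydroxy-4-methoxyphenyl)-3-(2,3-dimethoxyphenyl)propane-1,3-dione | COc1cc(O)c(C(=O)CC(=O)c2cccc(OC)c2OC)cc1O | intermediate
5 | 2-[3-(2,3-dimethoxyphenyl)-3-oxopropanoyl]-5-methoxy-1,4-benzoquinone (diketo tautomer drawn) | COC1=CC(=O)C(C(=O)CC(=O)c2cccc(OC)c2OC)=CC1=O | intermediate
6 | 5,8-dihydroxy-7-methoxy-2-(2,3-dimethoxyphenyl)-4H-chromen-4-one | O=c1cc(-c2cccc(OC)c2OC)oc2c(O)c(OC)cc(O)c12 | intermediate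
7 | 5-hydroxy-2',3',7,8-tetramethoxyflavone | COc1cccc(-c2cc(=O)c3c(O)cc(OC)c(OC)c3o2)c1OC | target

Total step count: 5. Longest linear sequence: 5 steps (1 to 7; 3 is a purchased reagent). Where 2 can be bought, the route shortens to four steps.

Steps most likely to fail

Step 4. The closure could be overtaken by electron transfer from the hydroquinone being formed to quinone not yet cyclised, by intermolecular carbon–carbon bond formation at the diketone carbon, or the chelated enol could fail to turn its oxygen toward C8a. The fallback reaches 6 by known chemistry, setting out from 3 and coming back at 6. Compound 3 would acylate the lithium polyanion of purchased 2',6'-dihydroxy-4'-methoxyacetophenone F1 (LiN(SiMe3)2, THF, −78 °C to rt) to give 1-(2,6-dihydroxy-4-methoxyphenyl)-3-(2,3-dimethoxyphenyl)propane-1,3-dione F2. Acid cyclodehydration (H2SO4, AcOH, 95 °C) would close the pyranone through a phenolic oxygen to 5-hydroxy-7-methoxy-2-(2,3-dimethoxyphenyl)-4H-chromen-4-one F3; the two ortho hydroxyls of F2 are equivalent, so only one flavone can form. Elbs persulfate oxidation (K2S2O8, aqueous KOH, pyridine, rt) would introduce oxygen para to the C5 hydroxyl, at C8, as potassium 2-(2,3-dimethoxyphenyl)-5-hydroxy-7-methoxy-4-oxo-4H-chromen-8-yl sulfate F4. Hydrolysis of F4 (aqueous HCl, Na2SO3, 90 °C) would give 6, and step 5 follows unchanged.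

Step 3. Ring closure could begin while the oxidant is still present, so that cyclised hydroquinone is oxidised further while part of 4 remains, or the acylquinone could decay while the filtrate is handled. The fallback no longer tries to hold the quinone: it sets out from 4 and comes back at 6. Compound 4 would be stirred with an excess of Ag2O and 2,6-lutidine in CH2Cl2, so that oxidation, closure and a second oxidation run in one flask to the isolable 2-(2,3-dimethoxyphenyl)-7-methoxy-4H-chromene-4,5,8-trione F5. Reduction of F5 with aqueous Na2S2O4 would then give 6.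

Step 2. Acylation could occur at a phenoxide oxygen instead of the enolate carbon, or the electron-rich polyanion could be oxidised by traces of air. The fallback protects the phenols, setting out from 2 and coming back at 4. Benzylation of 2 (BnBr, K2CO3, DMF, 60 °C) would give 2',5'-bis(benzyloxy)-4'-methoxyacetophenone F6. Its lithium enolate (LiN(SiMe3)2, 2.2 equiv, THF, −78 °C) would be acylated with 3 to 1-[2,5-bis(benzyloxy)-4-methoxyphenyl]-3-(2,3-dimethoxyphenyl)propane-1,3-dione F7. Neutral hydrogenolysis of F7 (H2, 10% Pd/C, EtOAc, rt) would release 4.

Further compounds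
F1 | step 4 | 2',6'-dihydroxy-4'-methoxyacetophenone (purchased) | CC(=O)c1c(O)cc(OC)cc1O
F2 | step 4 | 1-(2,6-dihydroxy-4-methoxyphenyl)-3-(2,3-dimethoxyphenyl)propane-1,3-dione | COc1cc(O)c(C(=O)CC(=O)c2cccc(OC)c2OC)c(O)c1
F3 | step 4 | 5-hydroxy-7-methoxy-2-(2,3-dimethoxyphenyl)-4H-chromen-4-one | COc1cc(O)c2c(c1)oc(-c1cccc(OC)c1OC)cc2=O
F4 | step 4 | potassium 2-(2,3-dimethoxyphenyl)-5-hydroxy-7-methoxy-4-oxo-4H-chromen-8-yl sulfate | COc1cc(O)c2c(c1OS(=O)(=O)[O-])oc(-c1cccc(OC)c1OC)cc2=O.[K+]
F5 | step 3 | 2-(2,3-dimethoxyphenyl)-7-methoxy-4H-chromene-4,5,8-trione | COC1=CC(=O)C2=C(OC(=CC2=O)c2cccc(OC)c2OC)C1=O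
F6 | step 2 | 2',5'-bis(benzyloxy)-4'-methoxyacetophenone | CC(=O)c1cc(OCc2ccccc2)c(OC)cc1OCc1ccccc1
F7 | step 2 | 1-[2,5-bis(benzyloxy)-4-methoxyphenyl]-3-(2,3-dimethoxyphenyl)propane-1,3-dione | COc1cc(OCc2ccccc2)c(C(=O)CC(=O)c2cccc(OC)c2OC)cc1OCc1ccccc1
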